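**Assumption:** The route is written for the ProPhenol enantiomer that, with Et2Zn, directs the ynone enolate to the Si face of aldehyde 10 (giving 5S).

Ar = 7-methoxy-4-oxo-2-(2-phenylethyl)-4H-chromen-6-yl. Target numbering (C2–C8a) is used for the tetrahydrochromone atoms throughout. The route has not been run; it is a design.

## Retrosynthetic overview

1. Target 18 ⇐ acid removal of a 6,7-acetonide and a 5-O-TES group from bicycle 17.
2. 17 ⇐ acyclic ester–ynone 15: one operation closes the carbocycle (C4a–C8a, Dieckmann-type) and the γ-pyrone (O1–C2, 6-endo-dig oxa-Michael).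
3. 15 ⇐ aldol (C4a–C5, sets C5) of methyl ynone 13 with aldehyde 10.
4. 10 ⇐ D-gluconate diacetonide 7 + phenol 5 by Mitsunobu inversion (sets C8; C6 and C7 come from the sugar), then glycol cleavage.
5. Ring order: aromatic chromone 5 first (from acetophenone 2); the carbocycle and the second pyranone are formed together, last.

## Route

Step 1
Reactants: 1 2-methoxybenzene-1,4-diol (methoxyhydroquinone)
Product: 2 1-(2,5-dihydroxy-4-methoxyphenyl)ethan-1-one
Conditions: AcOH, BF3·OEt2 (as solvent/Lewis acid), 90 °C; then H2O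
Reagents that add atoms: acetic acid CC(=O)O
Why: Friedel–Crafts (Nencki-type) C-acylation occurs at the position para to OMe and ortho to OH, which is the most activated site and gives a BF2-chelated o-hydroxy ketone.

Step 2
Reactants: 2 1-(2,5-dihydroxy-4-methoxyphenyl)ethan-1-one; 3 ethyl 3-phenylpropanoate
Product: 5 6-hydroxy-7-methoxy-2-(2-phenylethyl)-4H-chromen-4-one (ArOH), via aryl 1,3-diketone 4 (not isolated)
Conditions: NaH (5 equiv), THF, reflux; then conc. HCl, AcOH, 90 °C
Reagents that add atoms: none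
Why: Claisen condensation of the acetophenone polyanion with the ester, then acid cyclodehydration of the o-hydroxyaryl β-diketone, is the standard 2-(2-phenylethyl)chromone synthesis; only the ortho OH can close the ring.

Step 3
Reactants: 6 D-glucono-1,5-lactone
Product: 7 methyl 3,4:5,6-di-O-isopropylidene-D-gluconate (free 2-OH)
Conditions: Me2C(OMe)2, acetone, MeOH, TsOH·H2O (cat.), rt, 48 h
Reagents that add atoms: 2,2-dimethoxypropane COC(C)(C)OC; methanol CO
Why: Acid-catalysed lactone methanolysis and thermodynamic acetalisation of the 3,4- and 5,6-diols is a known one-step preparation that leaves only the α-hydroxy ester OH free.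

Step 4
Reactants: 7 methyl 3,4:5,6-di-O-isopropylidene-D-gluconate; 5 ArOH
Product: 8 methyl 3,4:5,6-di-O-isopropylidene-2-O-Ar-D-mannonate
Conditions: PPh3, DIAD, THF, 0 °C → rt
Reagents that add atoms: none
Why: Mitsunobu etherification of an α-hydroxy ester with a phenol proceeds by clean SN2 inversion (D-gluco → D-manno at C2), which sets the future C8 with OAr cis to O-7.

Step 5
Reactants: 8 methyl 3,4:5,6-di-O-isopropylidene-2-O-Ar-D-mannonate
Product: 10 methyl 4-O-Ar-2,3-O-isopropylidene-aldehydo-D-arabinuronate (C1–C5 of the mannonate, C5 now CHO), via 5,6-diol 9 (not isolated)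
Conditions: H5IO6 (1.3 equiv), EtOAc, rt; used crude
Reagents that add atoms: none
Why: Periodic acid hydrolyses the terminal acetonide selectively and cleaves the resulting 1,2-diol (Malaprade cleavage), while the internal trans-acetonide, ester and aryl ether are untouched.

Step 6
Reactants: 11 4-phenylbut-1-yne
Product: 13 6-phenylhex-3-yn-2-one, via lithium acetylide 12 (not isolated)
Conditions: n-BuLi, THF, −78 °C; MeC(O)N(OMe)Me, −78 → 0 °C; aq. NH4Cl
Reagents that add atoms: N-methoxy-N-methylacetamide CC(=O)N(C)OC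
Why: Acylation of a lithium acetylide with a Weinreb amide stops at the ketone because the chelated tetrahedral adduct only collapses on work-up.

Step 7
Reactants: 10 aldehyde; 13 6-phenylhex-3-yn-2-one (1.5 equiv)
Product: 14 (5S)-β-hydroxy ynone MeO2C–CH(OAr)–[3,4-trans-acetonide]–CH(OH)–CH2–CO–C≡C–CH2CH2Ph (L-gulo configuration at C2–C5 of the sugar chain)
Conditions: ProPhenol (10 mol%; the enantiomer that gives the 5S product), Et2Zn (20 mol%), 4 Å MS, THF, 0 °C → rt
Reagents that add atoms: none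
Why: The Trost dinuclear Zn–ProPhenol direct aldol is established for methyl ynone donors; catalyst-controlled Si-face addition gives the 5S carbinol (5,6-syn, which becomes 5,6-trans in the ring), against the substrate's Felkin preference.

Step 8
Reactants: 14 (5S)-β-hydroxy ynone
Product: 15 5-O-triethylsilyl ether of 14
Conditions: TESOTf, 2,6-lutidine, CH2Cl2, −78 °C
Reagents that add atoms: triethylsilyl triflate CC[Si](CC)(CC)OS(=O)(=O)C(F)(F)F
Why: Silylation with a non-nucleophilic base blocks the 5-OH, which would otherwise add 6-endo to the ynone to give a dihydropyranone, and does not touch the ynone.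

Step 9
Reactants: 15 TES-protected ester–ynone
Product: 17 5-O-triethylsilyl-6,7-O-isopropylidene derivative of the target (configuration at C5–C8 as in 18), via cyclic 2-alkynoyl β-diketone 16 (not isolated)
Conditions: LiHMDS (1.15 equiv), THF (0.01 M), −78 → −30 °C; then AcOH (1.3 equiv), Et3N (1 equiv), −30 °C → rt
Reagents that add atoms: none
Why: Proposed new method: LiHMDS deprotonates the only ketone α-CH2 (C4a), whose enolate attacks the activated α-aryloxy methyl ester 6-exo-trig (Dieckmann/intramolecular Claisen, driven by formation of the β-diketonate) to close the carbocycle; on buffering, the C8a enol oxygen adds 6-endo-dig to the ynone to close the γ-pyrone and remove the last C4a–H, so the 5-silyloxy group can no longer eliminate; the closest known reactions are Dieckmann condensation and the base-mediated cyclisation of acetylenic β-diketones and o-hydroxyaryl ynones to γ-pyrones/chromones; no stereocentre is formed and C5–C8 are spectators.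

Step 10
Reactants: 17 protected bicycle
Product: 18 target, (5S,6R,7S,8S)-5,6,7-trihydroxy-8-(ArO)-2-(2-phenylethyl)-5,6,7,8-tetrahydro-4H-chromen-4-one
Conditions: AcOH/H2O (4:1), 45 °C
Reagents that add atoms: none
Why: Mild aqueous acid hydrolyses the strained trans-fused acetonide and the secondary TES ether by Si–O and acetal C–O cleavage, so no ring C–O bond is broken and all four stereocentres are retained.

## Compound list

1 | 2-methoxybenzene-1,4-diol | COc1cc(O)ccc1O | starting material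
2 | 1-(2,5-dihydroxy-4-methoxyphenyl)ethan-1-one | CC(=O)c1cc(O)c(OC)cc1O | intermediate
3 | ethyl 3-phenylpropanoate | CCOC(=O)CCc1ccccc1 | starting material
4 | 1-(2,5-dihydroxy-4-methoxyphenyl)-5-phenylpentane-1,3-dione | O=C(CC(=O)CCc1ccccc1)c1cc(O)c(OC)cc1O | intermediate
5 | 6-hydroxy-7-methoxy-2-(2-phenylethyl)-4H-chromen-4-one (ArOH) | COc1cc2oc(CCc3ccccc3)cc(=O)c2cc1O | intermediate
6 | D-glucono-1,5-lactone | O=C1O[C@H](CO)[C@@H](O)[C@H](O)[C@H]1O | starting material
7 | methyl 3,4:5,6-di-O-isopropylidene-D-gluconate | COC(=O)[C@H](O)[C@H]1OC(C)(C)O[C@@H]1[C@H]1COC(C)(C)O1 | intermediate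
8 | methyl 3,4:5,6-di-O-isopropylidene-2-O-Ar-D-mannonate | COc1cc2oc(CCc3ccccc3)cc(=O)c2cc1O[C@H](C(=O)OC)[C@H]1OC(C)(C)O[C@@H]1[C@H]1COC(C)(C)O1 | intermediate
9 | methyl 3,4-O-isopropylidene-2-O-Ar-D-mannonate (5,6-diol) | COc1cc2oc(CCc3ccccc3)cc(=O)c2cc1O[C@H](C(=O)OC)[C@H]1OC(C)(C)O[C@@H]1[C@H](O)CO | intermediate
10 | methyl 4-O-Ar-2,3-O-isopropylidene-aldehydo-D-arabinuronate | COc1cc2oc(CCc3ccccc3)cc(=O)c2cc1O[C@H](C(=O)OC)[C@H]1OC(C)(C)O[C@@H]1C=O | intermediate
11 | 4-phenylbut-1-yne | C#CCCc1ccccc1 | starting material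
12 | lithium 4-phenylbut-1-yn-1-ide | [Li]C#CCCc1ccccc1 | intermediate
13 | 6-phenylhex-3-yn-2-one | CC(=O)C#CCCc1ccccc1 | intermediate
14 | (5S)-β-hydroxy ynone (methyl 2-O-Ar-6-deoxy-3,4-O-isopropylidene-L-gulo-heptonate with C7 = ketone bearing 4-phenylbut-1-ynyl) | COc1cc2oc(CCc3ccccc3)cc(=O)c2cc1O[C@H](C(=O)OC)[C@H]1OC(C)(C)O[C@@H]1[C@@H](O)CC(=O)C#CCCc1ccccc1 | intermediate
15 | 5-O-triethylsilyl ether of 14 | COc1cc2oc(CCc3ccccc3)cc(=O)c2cc1O[C@H](C(=O)OC)[C@H]1OC(C)(C)O[C@@H]1[C@@H](O[Si](CC)(CC)CC)CC(=O)C#CCCc1ccccc1 | intermediate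
16 | cyclic β-diketone (enol form): 8-OAr, 6,7-O-isopropylidene, 5-OTES cyclohexenol carrying the 5-phenylpent-2-ynoyl group at C4a | COc1cc2oc(CCc3ccccc3)cc(=O)c2cc1O[C@@H]1C(O)=C(C(=O)C#CCCc2ccccc2)[C@H](O[Si](CC)(CC)CC)[C@H]2OC(C)(C)O[C@H]12 | intermediate
17 | 5-O-triethylsilyl-6,7-O-isopropylidene derivative of 18 | COc1cc2oc(CCc3ccccc3)cc(=O)c2cc1O[C@@H]1c2oc(CCc3ccccc3)cc(=O)c2[C@H](O[Si](CC)(CC)CC)[C@H]2OC(C)(C)O[C@H]12 | intermediate
18 | (5S,6R,7S,8S)-5,6,7-trihydroxy-8-(ArO)-2-(2-phenylethyl)-5,6,7,8-tetrahydro-4H-chromen-4-one | COc1cc2oc(CCc3ccccc3)cc(=O)c2cc1O[C@@H]1c2oc(CCc3ccccc3)cc(=O)c2[C@H](O)[C@@H](O)[C@@H]1O | target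

## Summary

Total step count: 10. Longest linear sequence: 8 (steps 1, 2, 4, 5, 7, 8, 9, 10).

Steps most likely to fail:

1. **Step 9 (cascade).** The lithium enolate may eliminate the β-silyloxy group or epimerise C8 before it acylates. The fallback sets out from 15 and comes back at 17. Me3SnOH (1,2-dichloroethane, 60 °C) cleaves the methyl ester to the carboxylic acid F1. C6F5OH/EDC converts it into the pentafluorophenyl ester F2. Soft enolisation (MgBr2·OEt2, i-Pr2NEt, CH2Cl2, 0 °C) then C-acylates C4a intramolecularly without a free lithium enolate, and Et3N closes the pyranone to give 17.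

2. **Step 7 (aldol).** Catalyst control may not override the Felkin preference of the α-alkoxy aldehyde. The fallback sets out from 10 and 13 and comes back at 18. The lithium enolate of 13 (LDA, THF, −78 °C) adds under substrate control to give the 5R aldol F3. TESOTf/2,6-lutidine gives the silyl ether F4, and the same LiHMDS cascade gives the 5-epi bicycle F5. HF·pyridine frees the 5R alcohol F6, and Dess–Martin periodinane oxidises it to the 5-ketone F7. NaBH4/CeCl3 (MeOH, −78 °C) delivers hydride axially to give the 5S alcohol F8 (equatorial OH, trans to O-6). 80% AcOH then hydrolyses the acetonide to 18.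

3. **Step 4 (Mitsunobu).** The hindered α-hydroxy ester may react sluggishly with the chromone phenol. The fallback sets out from 7 and comes back at 8. Tf2O/pyridine (CH2Cl2, −20 °C) gives the 2-O-triflate F9, which the potassium phenoxide of 5 (K2CO3, 18-crown-6, MeCN, rt) displaces with the same inversion.

## Further compounds

F1 | step 9 | carboxylic acid of 15 (methyl ester hydrolysed) | COc1cc2oc(CCc3ccccc3)cc(=O)c2cc1O[C@H](C(=O)O)[C@H]1OC(C)(C)O[C@@H]1[C@@H](O[Si](CC)(CC)CC)CC(=O)C#CCCc1ccccc1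
F2 | step 9 | pentafluorophenyl ester of F1 | COc1cc2oc(CCc3ccccc3)cc(=O)c2cc1O[C@H](C(=O)Oc1c(F)c(F)c(F)c(F)c1F)[C@H]1OC(C)(C)O[C@@H]1[C@@H](O[Si](CC)(CC)CC)CC(=O)C#CCCc1ccccc1
F3 | step 7 | (5R)-epimer of 14 | COc1cc2oc(CCc3ccccc3)cc(=O)c2cc1O[C@H](C(=O)OC)[C@H]1OC(C)(C)O[C@@H]1[C@H](O)CC(=O)C#CCCc1ccccc1
F4 | step 7 | 5-O-triethylsilyl ether of F3 | COc1cc2oc(CCc3ccccc3)cc(=O)c2cc1O[C@H](C(=O)OC)[C@H]1OC(C)(C)O[C@@H]1[C@H](O[Si](CC)(CC)CC)CC(=O)C#CCCc1ccccc1
F5 | step 7 | 5-epimer of 17 | COc1cc2oc(CCc3ccccc3)cc(=O)c2cc1O[C@@H]1c2oc(CCc3ccccc3)cc(=O)c2[C@@H](O[Si](CC)(CC)CC)[C@H]2OC(C)(C)O[C@H]12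
F6 | step 7 | 5-epi-6,7-O-isopropylidene derivative of 18 (5R alcohol) | COc1cc2oc(CCc3ccccc3)cc(=O)c2cc1O[C@@H]1c2oc(CCc3ccccc3)cc(=O)c2[C@@H](O)[C@H]2OC(C)(C)O[C@H]12
F7 | step 7 | 5-oxo-6,7-O-isopropylidene analogue of 18 (5-ketone) | COc1cc2oc(CCc3ccccc3)cc(=O)c2cc1O[C@@H]1c2oc(CCc3ccccc3)cc(=O)c2C(=O)[C@H]2OC(C)(C)O[C@H]12
F8 | step 7 | 6,7-O-isopropylidene derivative of 18 (5S alcohol) | COc1cc2oc(CCc3ccccc3)cc(=O)c2cc1O[C@@H]1c2oc(CCc3ccccc3)cc(=O)c2[C@H](O)[C@H]2OC(C)(C)O[C@H]12
F9 | step 4 | methyl 3,4:5,6-di-O-isopropylidene-2-O-(trifluoromethylsulfonyl)-D-gluconate | COC(=O)[C@H](OS(=O)(=O)C(F)(F)F)[C@H]1OC(C)(C)O[C@@H]1[C@H]1COC(C)(C)O1
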